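Eremophilane numbering is used for every intermediate, including the monocyclic ones (ring A = C1–C5 and C10, ring B = C5–C10, C11 = carbinol carbon of the C7 side chain). β is the face of ring B that carries the C7 side chain (the C5 methyl and H-10 end up there too); α is the opposite face.

## The problem

The target is a cis-fused eremophilane. Ring A holds the C2 ketone and the 4β,5β-dimethyl pair, ring B holds the 7β-isopropenyl group and a cis-8α,9α-diol esterified with two different acids, and H-10 is β. Six ring stereocentres run without a gap from C4 through C5, C10, C9 and C8 to C7, with C5 quaternary and flanked by two of them; a seventh lies in the (R)-2-methylbutanoate. C7 is the natural anchor: it can be bought with a terpene and can set the C9 carbinol of a ring B cyclohexenol. That carbinol can pass its configuration to C5 in a [3,3] shift, C5 then fixes C10 through a tether, and C4 depends on enolate geometry. The two oxygens are the hard part: both lie on the concave α face, and an α substituent on C9 is syn-axial to C2 and C4 of ring A, so an external reagent is not expected to reach C9 from that side, while the β face at C8 is screened by C11. The fragile groups are the isopropenyl alkene (it would compete in every alkene oxidation), the vicinal cis-diester (acyl shift between O8 and O9), the tiglate, the α-centre of the 2-methylbutanoate, and the 9α-oxygen, which can close on the C2 ketone. The isopropenyl group is therefore carried as its hydrate, whose C11 hydroxyl serves three times as an internal delivery group, and both esters go on late. The key step rests on one feature: C10 lies between C1 (α to the C2 ketone) and C9, so a C1 enolate held on C5 by the C2–C3–C4 chain can attack the C10 end of a C8–C9–C10 π-allyl of ring B. This closes ring A, sets the cis fusion, and leaves the C8=C9 alkene where the two oxygens are needed.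

## Retrosynthesis

**Isopropenyl group and esters (30 ⇒ 29 ⇒ 27 + 28; 26 ⇒ 24 + 25).** The C11=C12 alkene is traced back to tertiary alcohol 29, and the two acyl C–O bonds are cut one at a time. Dehydration comes last because the alkene would not survive the oxidations and the hydroxyl is needed earlier. The 2-methylbutanoate goes on O8 of 24 while O9 is still locked in a ketal, so no acyl shift is possible; the tiglate then goes on the freed, hindered O9 of 27. The reverse order would leave a tiglate next to a free equatorial hydroxyl, where migration is downhill. The forward steps must acylate without epimerising 25 and eliminate toward a methyl group rather than toward C7.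

**The C8 and C9 oxygens (24 ⇒ 23 ⇒ 22 ⇒ 20).** Both C–O bonds are traced to the C8=C9 alkene of 20. Direct cis-dihydroxylation, or iodonium-based hydroxylation with neighbouring acetate, was set aside because either needs an external oxygen to bond to C9 from the α face, between C2 and C4. Instead, the C11 hydroxyl directs an epoxide onto the β face, and the C2 ketone, as its hemiketal, opens it at C9 from the α face from inside the molecule. This gives bridged ketal 22, which also protects C2 and O9. C8 then has the wrong configuration and is corrected by oxidation to 23 and hydroxyl-directed reduction to 24. This costs more steps than a direct dihydroxylation, but each new centre has a stated cause.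

**Ring A (20 ⇒ 19 ⇒ 18).** The C1–C10 bond is cut. Precursor 18 is a single ring with an acyclic β-keto ester arm on C5 and an allylic carbonate at C8, cis to the arm. Cutting C1–C10 rather than C5–C10 or C4–C5 keeps the quaternary centre in the monocycle, where a sigmatropic shift can make it, and makes the cis fusion a consequence of mechanism. The forward reaction must ionise a hindered secondary carbonate and attack C10 with carbon.

**The arm and the C8 leaving group (18 ⇒ 17 ⇒ 15 + 16; 15 ⇒ 14 ⇒ 13).** The C1–C2 bond comes from a crossed Claisen condensation of ester 15 with methyl acetate 16. The C8 oxygen comes from allylic oxidation of 13 to enone 14, where C8 is the only allylic methylene. Reduction to 15 must give the 8α-alcohol, and this is asked of the C11 hydroxyl (internal hydride delivery), not of an external hydride that would face a hindered β side. Oxidation before the condensation keeps chromium away from the β-keto ester.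

**One-carbon homologation (13 ⇒ 12 ⇒ 9 + 10).** C3 is a methylene in the target but a carboxyl carbon after the sigmatropic step, so the C2–C3 bond is cut by an Arndt–Eistert sequence, with C2 coming from 10. This is shorter than reduction, activation and cyanide displacement at a neopentyl-like carbon, and C4 migrates with retention.

**Quaternary C5 and C4 (9 ⇒ 6).** The C4–C5 bond is cut by an Ireland–Claisen rearrangement of propanoate 6. C5 is fixed by the C9 oxygen (suprafacial shift) and C4 by ketene acetal geometry. An alkylation or conjugate addition at C5 would have no such relay from C7. The forward step needs a trans ester (C9–O pseudo-axial with the side chain equatorial) and a geometrically defined ketene acetal.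

**Ring B from the chiral pool (6 ⇒ 4 + 5; 4 ⇒ 3 ⇒ 2 ⇒ 1).** The ester C–O bond is made with inversion (Mitsunobu, acid 5) from cis alcohol 4, the expected product of 1,2-reduction of enone 3. Enone 3 is traced to (+)-3-carene 1 by allylic oxidation to 2 and hydrative opening of the cyclopropane. The carane already holds the meta relation between the methyl-bearing carbon and the side-chain carbon, the gem-dimethyl carbon that becomes C11, and the correct absolute configuration at the future C7. An asymmetric conjugate addition to a cyclohexenone would also give C7 but would then need a regioselective desaturation on the far side of the ring.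

## Roads not taken

**Alternative 1: Diels–Alder construction of ring A.** The cut is through C3–C4 and C5–C10. The forward step is a chiral-Lewis-acid-catalysed cycloaddition of tiglaldehyde A1 with 2-silyloxydiene A2, which carries C9 and C8 as a dioxolane, to give adduct A3.
- Merits: it is convergent and catalytic. The E geometry of A1 becomes the cis 4,5-dimethyl pair, C10 is set in the same step, C2 arrives as a silyl enol ether, and the C9 oxygen is in place before any ring can screen it. In this last respect it is better than the chosen plan.
- Weak points: A1 is a sluggish α,β-disubstituted dienophile; α-methyl enals tend toward exo-aldehyde adducts, whereas the cis relation of C6 and C9 needs the endo mode; and the resident dioxolane centre may oppose the catalyst. Ring B is still missing after A3: C7 with its side chain and stereocentre must be inserted between C6 and C8, and C8 is only at the primary alcohol level.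
- Comparison: the chosen plan buys ring B with C7 in two steps and spends its effort on the oxygens; Alternative 1 gets ring A cheaply and spends it on ring B. Against the better C9 handling of Alternative 1, the chosen plan sets a short, stereochemically relayed entry to the quaternary centre.

**Alternative 2: Stetter closure of ring B.** The cut is C9–C10. A carbene catalyst turns the C9 aldehyde of enone-aldehyde A4 into an acyl anion equivalent that adds to C10, giving decalin-2,9-dione A5.
- Merits: the 1,4 relation of C2 and C9 is the natural Stetter retron. A5 has a C9 carbonyl, from which the 9α-alcohol would come by hydride attack from the convex face and the 8α-oxygen by enolate oxidation at the open face of C8. That is shorter than the five operations the chosen route uses after its key step, so on this point Alternative 2 is better.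
- Weak points: A4 needs the quaternary C5 with two different arms and the C7 centre set on an open chain, with no relay between them. The cis fusion rests on catalyst and substrate bias at a centre (C10) that is α to the new ketone and can epimerise. The two ketones and the two enolisation sites of the C9 ketone must later be told apart.
- Comparison: the chosen plan fixes C10 by mechanism at a carbon that cannot enolise after step 13 and takes C7 from the chiral pool, and it pays for this with a longer oxygenation sequence.

**Alternative 3: Hydrogen-atom-transfer radical cyclisation at C5.** The cut is C5–C6. A metal hydride transfers a hydrogen atom to the exocyclic methylene of bridged ketal A6, and the tertiary C5 radical adds to the tethered acrylate to give tricycle A7.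
- Merits: the quaternary centre is made under mild radical conditions, and both oxygens and the bridged ketal are present before ring B closes, so the concave-face problem does not arise. The same ketal device appears in the chosen endgame, and Alternative 3 has it earlier and more cheaply at that stage.
- Weak points: A6 is a long build in itself (C4, C10, C9 and C8 must be set first). The radical step decides the ring fusion and leaves C7 to a hydrogen-atom quench, and the C7 ester must still become isopropenyl next to a protected oxygen.
- Comparison: the chosen plan makes C5 by a sigmatropic shift with a defined stereochemical source and is shorter overall to the bicycle, while Alternative 3 is neater in how it brings in the oxygens.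

Key step: step 12

Assumption: (+)-3-carene (1) and (R)-2-methylbutanoic acid (25) are bought as single enantiomers; the ester stereocentre of the target is R as drawn and is carried in unchanged.

## Route

Step 1
Reactants: 1 (+)-3-carene
Product: 2 (1R,6S)-4,7,7-trimethylbicyclo[4.1.0]hept-3-en-2-one (car-3-en-5-one)
Conditions: t-BuOOH (aq.), CrO3 (cat.), CH2Cl2, rt
Reagents that add atoms: tert-butyl hydroperoxide, CC(C)(C)OO
Why: Chromium-catalysed allylic oxidation; the methylene next to the unsubstituted alkene carbon is oxidised, which gives the β-methyl enone conjugated with the cyclopropane, and neither stereocentre is touched.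

Step 2
Reactants: 2 car-3-en-5-one
Product: 3 (5S)-5-(2-hydroxypropan-2-yl)-3-methylcyclohex-2-en-1-one
Conditions: H2SO4 (10 % aq.), THF, rt
Reagents that add atoms: water, O
Why: Acid-catalysed homoconjugate addition of water to a cyclopropyl enone: the exocyclic cyclopropane bond aligned with the carbonyl π system opens toward the tertiary cation, which water captures. The untouched ring carbon of the carane becomes C7 with the configuration the target needs.

Step 3
Reactants: 3 hydroxy enone
Product: 4 (1S,5S)-5-(2-hydroxypropan-2-yl)-3-methylcyclohex-2-en-1-ol (cis, 9β-OH)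
Conditions: NaBH4, CeCl3·7H2O, MeOH, −40 °C
Reagents that add atoms: none
Why: Luche 1,2-reduction; axial hydride attack on the half-chair with the C7 substituent equatorial should give the pseudo-equatorial alcohol cis to the side chain.

Step 4
Reactants: 4 cis allylic alcohol; 5 propanoic acid
Product: 6 (1R,5S)-5-(2-hydroxypropan-2-yl)-3-methylcyclohex-2-en-1-yl propanoate (trans, 9α-O)
Conditions: PPh3, diisopropyl azodicarboxylate, THF, 0 °C to rt
Reagents that add atoms: none
Why: Mitsunobu esterification with inversion at C9; the tertiary alcohol is inert and, lying on the β face, cannot displace the activated β oxygen.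

Step 5
Reactants: 6 trans propanoate
Product: 9 (2R)-2-[(1S,5R)-5-(2-hydroxypropan-2-yl)-1-methylcyclohex-2-en-1-yl]propanoic acid, via Z silyl ketene acetal 7 (not isolated), via trimethylsilyl ester 8 (not isolated)
Conditions: LiN(i-Pr)2, THF–DMPU, −78 °C; Me3SiCl; −78 to 65 °C; then 1 M HCl
Reagents that add atoms: none
Why: Ireland–Claisen rearrangement: enolisation in the presence of DMPU gives the Z ketene acetal (C-methyl cis to OSiMe3), and the pseudo-axial 9α C–O bond delivers C4 suprafacially to the α face of C5. In the boat-like transition state usual for cyclohexenyl esters, methyl and silyloxy both point away from the ring, which sets C4 as drawn; the transient silyl groups on the acid and on O11 are lost in the acidic work-up.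

Step 6
Reactants: 9 Claisen acid; 10 (trimethylsilyl)diazomethane
Product: 12 (3R)-1-diazo-3-[(1S,5R)-5-(2-hydroxypropan-2-yl)-1-methylcyclohex-2-en-1-yl]butan-2-one, via mixed carbonic anhydride 11 (not isolated)
Conditions: i-BuOCOCl, N-methylmorpholine, THF, −15 °C; then 10, MeCN, 0 °C to rt
Reagents that add atoms: none
Why: First half of an Arndt–Eistert homologation; the mixed anhydride activates only the carboxylate and leaves the tertiary alcohol alone, and the diazo carbon is acylated with loss of the silyl group. C4 is not enolised.

Step 7
Reactants: 12 diazoketone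
Product: 13 methyl (3S)-3-[(1R,5R)-5-(2-hydroxypropan-2-yl)-1-methylcyclohex-2-en-1-yl]butanoate
Conditions: AgO2CPh (cat.), Et3N, MeOH, rt, dark
Reagents that add atoms: methanol, CO
Why: Silver-catalysed Wolff rearrangement; C4 migrates with retention and methanol traps the ketene, so C3 is now a methylene and the former diazo carbon is C2.

Step 8
Reactants: 13 homologated ester
Product: 14 methyl (3S)-3-[(1R,5R)-5-(2-hydroxypropan-2-yl)-1-methyl-4-oxocyclohex-2-en-1-yl]butanoate (C8 enone)
Conditions: CrO3, 3,5-dimethylpyrazole, CH2Cl2, −20 °C
Reagents that add atoms: chromium trioxide, O=[Cr](=O)=O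
Why: Allylic oxidation with the chromium trioxide–dimethylpyrazole complex; C8 is the only allylic methylene because C5 is quaternary, and the tertiary alcohol and the ester are inert to hexavalent chromium under these conditions.

Step 9
Reactants: 14 enone
Product: 15 methyl (3S)-3-[(1R,4S,5S)-4-hydroxy-5-(2-hydroxypropan-2-yl)-1-methylcyclohex-2-en-1-yl]butanoate (8α-OH)
Conditions: Me4N[BH(OAc)3], MeCN–AcOH, −25 °C
Reagents that add atoms: none
Why: Hydroxyl-directed reduction of a β-hydroxy ketone: the C11 oxygen, bound to boron, lies over the β face of C8 and delivers hydride there, giving the 8α-alcohol (trans to the side chain, cis to the C5 arm). An external hydride would meet the side chain on that face.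

Step 10
Reactants: 15 hydroxy ester; 16 methyl acetate
Product: 17 methyl (5S)-5-[(1R,4S,5S)-4-hydroxy-5-(2-hydroxypropan-2-yl)-1-methylcyclohex-2-en-1-yl]-3-oxohexanoate
Conditions: 16, LiN(i-Pr)2 (excess), THF, −78 °C; then 15, −78 to −30 °C; 1 M HCl
Reagents that add atoms: none
Why: Crossed Claisen condensation of the methyl ester with the lithium enolate of methyl acetate; the two hydroxyls travel as alkoxides and the product is held as its enolate until the quench.

Step 11
Reactants: 17 β-keto ester diol
Product: 18 methyl (5S)-5-[(1R,4S,5S)-5-(2-hydroxypropan-2-yl)-4-(methoxycarbonyloxy)-1-methylcyclohex-2-en-1-yl]-3-oxohexanoate (8α allylic carbonate)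
Conditions: ClCO2Me, pyridine, CH2Cl2, 0 °C
Reagents that add atoms: methyl chloroformate, COC(=O)Cl
Why: Acylation of the secondary allylic alcohol with retention at C8; the tertiary alcohol is too hindered and pyridine does not enolise the β-keto ester.

Step 12
Reactants: 18 allylic carbonate
Product: 19 methyl 11-hydroxy-2-oxo-10βH-eremophil-8-ene-1α-carboxylate (cis-fused β-keto ester)
Conditions: Pd(PPh3)4 (10 mol %), THF, 65 °C
Reagents that add atoms: none
Why: Zerovalent palladium adds to the C9=C10 alkene anti to the α-carbonate and ionises it with inversion, placing the metal on the β face of a C8–C9–C10 π-allyl; the methyl carbonate ion loses CO2 and the methoxide formed deprotonates the β-keto ester, so no external base is needed. The closest known reaction type is the intramolecular Tsuji–Trost alkylation of a stabilised enolate with Pd(PPh3)4. Ring A closes in the 6-exo mode: the soft enolate carbon C1, held on C5 by the C2–C3–C4 chain, attacks C10 on the face away from palladium and the C8=C9 alkene is left outside the new ring. C10 is controlled by the two inversions together with the tether: the carbonate is on the face of the C5 arm, so C1 arrives on that same α face, H-10 ends β and the fusion is cis. C1 forms with its ester equatorial but is enolisable and is removed in step 13. The step needs C- over O-alkylation (an O-alkylated enol ether would be an allylic ether of a vinylogous carbonate and re-ionises, so the carbocycle is the thermodynamic outlet), attack at C10 and not C8 (C8 would give a bridged ring and is out of reach), and no diene formation (C5 is quaternary and H-7 is anti to palladium, so there is no syn β-hydrogen). The free C11 hydroxyl is a spectator because it sits on the palladium face and cannot attack the allyl anti to the metal.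

Step 13
Reactants: 19 bicyclic β-keto ester
Product: 20 11-hydroxy-10βH-eremophil-8-en-2-one
Conditions: LiCl, DMSO, H2O, 140 °C
Reagents that add atoms: none
Why: Krapcho dealkoxycarbonylation: chloride demethylates the ester and the β-keto carboxylate loses CO2, removing the labile C1 centre. C10 is not α to the ketone and keeps its configuration.

Step 14
Reactants: 20 alkenyl ketone
Product: 22 2α,9α-epoxy-2β-methoxy-10βH-eremophilane-8β,11-diol (bridged methyl ketal), via 8β,9β-epoxide 21 (not isolated)
Conditions: VO(acac)2 (cat.), t-BuOOH, CH2Cl2, 0 °C to rt; then MeOH, camphorsulfonic acid (cat.), rt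
Reagents that add atoms: tert-butyl hydroperoxide, CC(C)(C)OO; methanol, CO
Why: Vanadium-catalysed epoxidation directed by the homoallylic C11 hydroxyl places the epoxide on the β face. In acidic methanol the C2 ketone forms its hemiketal, whose axial hydroxyl is syn-axial to C9 and opens the epoxide there from the α face in a trans-diaxial 5-exo closure (intramolecular ketalisation of an epoxy ketone). C9 gains its α oxygen with inversion, C8 keeps the β hydroxyl, and C2 and O9 are protected in one bridged ketal.

Step 15
Reactants: 22 bridged ketal 8β-ol
Product: 23 2α,9α-epoxy-11-hydroxy-2β-methoxy-10βH-eremophilan-8-one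
Conditions: Dess–Martin periodinane, CH2Cl2, rt
Reagents that add atoms: none
Why: Dess–Martin oxidation of the only secondary alcohol; the tertiary alcohol and the ketal are inert, C9 is locked by the bridge and C7 keeps its equatorial substituent.

Step 16
Reactants: 23 C8 ketone
Product: 24 2α,9α-epoxy-2β-methoxy-10βH-eremophilane-8α,11-diol
Conditions: Me4N[BH(OAc)3], MeCN–AcOH, −25 °C
Reagents that add atoms: none
Why: Second hydroxyl-directed triacetoxyborohydride reduction: hydride is delivered from the C11 oxygen to the β face of C8, which is also the face anti to the axial C9–O bond, so the equatorial 8α-alcohol should form.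

Step 17
Reactants: 24 8α-alcohol; 25 (R)-2-methylbutanoic acid
Product: 26 2α,9α-epoxy-11-hydroxy-2β-methoxy-10βH-eremophilan-8α-yl (2R)-2-methylbutanoate
Conditions: N,N'-dicyclohexylcarbodiimide, DMAP (cat.), CH2Cl2, 0 °C to rt
Reagents that add atoms: none
Why: Steglich esterification of the only secondary alcohol; O9 is tied up in the ketal so no acyl shift is possible, and carbodiimide activation should not enolise the α-branched acid.

Step 18
Reactants: 26 ketal ester
Product: 27 9α,11-dihydroxy-2-oxo-10βH-eremophilan-8α-yl (2R)-2-methylbutanoate
Conditions: HCl (1 M aq.), THF, rt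
Reagents that add atoms: water, O
Why: Mild acid hydrolysis of the bridged methyl ketal frees the C2 ketone and the 9α-hydroxyl. The product may rest partly as the 2,9-hemiketal, which is in equilibrium with 27.

Step 19
Reactants: 27 hydroxy ketone; 28 (E)-2-methylbut-2-enoyl chloride (tigloyl chloride)
Product: 29 11-hydroxy-8α-[(2R)-2-methylbutanoyloxy]-9α-[(E)-2-methylbut-2-enoyloxy]-10βH-eremophilan-2-one
Conditions: pyridine, DMAP (cat.), CH2Cl2, 0 °C to rt
Reagents that add atoms: none
Why: DMAP-catalysed acylation with the acid chloride; the open hydroxy ketone is acylated and the hemiketal drains into it. The equatorial O8 ester has no drive to move to the hindered axial O9, and the tertiary alcohol is not acylated.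

Step 20
Reactants: 29 tertiary alcohol diester
Product: 30 8α-[(2R)-2-methylbutanoyloxy]-9α-[(E)-2-methylbut-2-enoyloxy]-10βH-eremophil-11-en-2-one (target)
Conditions: Burgess reagent (methyl N-(triethylammoniosulfonyl)carbamate), PhMe, 60 °C
Reagents that add atoms: none
Why: Burgess dehydration by syn elimination of the tertiary sulfamate: six methyl hydrogens are within reach, whereas the single C7 hydrogen is axial on the crowded α face next to the C8 ester, so the isopropenyl isomer should prevail. Ketone and esters are inert.

## Compound list

1 | (+)-3-carene, (1S,6R)-3,7,7-trimethylbicyclo[4.1.0]hept-3-ene | CC1=CC[C@@H]2[C@H](C1)C2(C)C | starting material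
2 | (1R,6S)-4,7,7-trimethylbicyclo[4.1.0]hept-3-en-2-one | CC1=CC(=O)[C@@H]2[C@H](C1)C2(C)C | intermediate
3 | (5S)-5-(2-hydroxypropan-2-yl)-3-methylcyclohex-2-en-1-one | CC1=CC(=O)C[C@H](C1)C(C)(C)O | intermediate
4 | (1S,5S)-5-(2-hydroxypropan-2-yl)-3-methylcyclohex-2-en-1-ol | CC1=C[C@@H](O)C[C@H](C1)C(C)(C)O | intermediate
5 | propanoic acid | CCC(=O)O | starting material
6 | (1R,5S)-5-(2-hydroxypropan-2-yl)-3-methylcyclohex-2-en-1-yl propanoate | CC1=C[C@H](OC(=O)CC)C[C@H](C1)C(C)(C)O | intermediate
7 | Z trimethylsilyl ketene acetal of 6 with O11 silylated | C/C=C(\O[Si](C)(C)C)O[C@H]1C=C(C)C[C@@H](C1)C(C)(C)O[Si](C)(C)C | intermediate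
8 | trimethylsilyl ester of 9 with O11 silylated | C[Si](C)(C)OC(=O)[C@H](C)[C@@]1(C)C[C@H](C(C)(C)O[Si](C)(C)C)CC=C1 | intermediate
9 | (2R)-2-[(1S,5R)-5-(2-hydroxypropan-2-yl)-1-methylcyclohex-2-en-1-yl]propanoic acid | OC(=O)[C@H](C)[C@@]1(C)C[C@H](C(C)(C)O)CC=C1 | intermediate
10 | (trimethylsilyl)diazomethane | C[Si](C)(C)C=[N+]=[N-] | starting material
11 | isobutyl carbonic anhydride of 9 | CC(C)COC(=O)OC(=O)[C@H](C)[C@@]1(C)C[C@H](C(C)(C)O)CC=C1 | intermediate
12 | (3R)-1-diazo-3-[(1S,5R)-5-(2-hydroxypropan-2-yl)-1-methylcyclohex-2-en-1-yl]butan-2-one | [N-]=[N+]=CC(=O)[C@H](C)[C@@]1(C)C[C@H](C(C)(C)O)CC=C1 | intermediate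
13 | methyl (3S)-3-[(1R,5R)-5-(2-hydroxypropan-2-yl)-1-methylcyclohex-2-en-1-yl]butanoate | COC(=O)C[C@H](C)[C@@]1(C)C[C@H](C(C)(C)O)CC=C1 | intermediate
14 | methyl (3S)-3-[(1R,5R)-5-(2-hydroxypropan-2-yl)-1-methyl-4-oxocyclohex-2-en-1-yl]butanoate | COC(=O)C[C@H](C)[C@@]1(C)C[C@H](C(C)(C)O)C(=O)C=C1 | intermediate
15 | methyl (3S)-3-[(1R,4S,5S)-4-hydroxy-5-(2-hydroxypropan-2-yl)-1-methylcyclohex-2-en-1-yl]butanoate | COC(=O)C[C@H](C)[C@@]1(C)C[C@H](C(C)(C)O)[C@@H](O)C=C1 | intermediate
16 | methyl acetate | CC(=O)OC | starting material
17 | methyl (5S)-5-[(1R,4S,5S)-4-hydroxy-5-(2-hydroxypropan-2-yl)-1-methylcyclohex-2-en-1-yl]-3-oxohexanoate | COC(=O)CC(=O)C[C@H](C)[C@@]1(C)C[C@H](C(C)(C)O)[C@@H](O)C=C1 | intermediate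
18 | methyl (5S)-5-[(1R,4S,5S)-5-(2-hydroxypropan-2-yl)-4-(methoxycarbonyloxy)-1-methylcyclohex-2-en-1-yl]-3-oxohexanoate | COC(=O)CC(=O)C[C@H](C)[C@@]1(C)C[C@H](C(C)(C)O)[C@@H](OC(=O)OC)C=C1 | intermediate
19 | methyl 11-hydroxy-2-oxo-10βH-eremophil-8-ene-1α-carboxylate | CC(C)(O)[C@H]1C[C@@]2(C)[C@H]([C@@H](C(=O)OC)C(=O)C[C@@H]2C)C=C1 | intermediate
20 | 11-hydroxy-10βH-eremophil-8-en-2-one | CC(C)(O)[C@H]1C[C@@]2(C)[C@H](CC(=O)C[C@@H]2C)C=C1 | intermediate
21 | 8β,9β-epoxy-11-hydroxy-10βH-eremophilan-2-one | CC(C)(O)[C@H]1C[C@@]2(C)[C@H](CC(=O)C[C@@H]2C)[C@H]3O[C@H]31 | intermediate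
22 | 2α,9α-epoxy-2β-methoxy-10βH-eremophilane-8β,11-diol | CC(C)(O)[C@H]1C[C@@]2(C)[C@@H]3C[C@](OC)(C[C@@H]2C)O[C@@H]3[C@H]1O | intermediate
23 | 2α,9α-epoxy-11-hydroxy-2β-methoxy-10βH-eremophilan-8-one | CC(C)(O)[C@H]1C[C@@]2(C)[C@@H]3C[C@](OC)(C[C@@H]2C)O[C@@H]3C1=O | intermediate
24 | 2α,9α-epoxy-2β-methoxy-10βH-eremophilane-8α,11-diol | CC(C)(O)[C@H]1C[C@@]2(C)[C@@H]3C[C@](OC)(C[C@@H]2C)O[C@@H]3[C@@H]1O | intermediate
25 | (R)-2-methylbutanoic acid | CC[C@@H](C)C(=O)O | starting material
26 | 2α,9α-epoxy-11-hydroxy-2β-methoxy-10βH-eremophilan-8α-yl (2R)-2-methylbutanoate | CC(C)(O)[C@H]1C[C@@]2(C)[C@@H]3C[C@](OC)(C[C@@H]2C)O[C@@H]3[C@@H]1OC(=O)[C@H](C)CC | intermediate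
27 | 9α,11-dihydroxy-2-oxo-10βH-eremophilan-8α-yl (2R)-2-methylbutanoate | CC(C)(O)[C@H]1C[C@@]2(C)[C@H](CC(=O)C[C@@H]2C)[C@H](O)[C@@H]1OC(=O)[C@H](C)CC | intermediate
28 | (E)-2-methylbut-2-enoyl chloride | C/C=C(\C)C(=O)Cl | starting material
29 | 11-hydroxy-8α-[(2R)-2-methylbutanoyloxy]-9α-[(E)-2-methylbut-2-enoyloxy]-10βH-eremophilan-2-one | CC(C)(O)[C@H]1C[C@@]2(C)[C@H](CC(=O)C[C@@H]2C)[C@H](OC(=O)/C(C)=C/C)[C@@H]1OC(=O)[C@H](C)CC | intermediate
30 | 8α-[(2R)-2-methylbutanoyloxy]-9α-[(E)-2-methylbut-2-enoyloxy]-10βH-eremophil-11-en-2-one | C=C(C)[C@H]1C[C@@]2(C)[C@H](CC(=O)C[C@@H]2C)[C@H](OC(=O)/C(C)=C/C)[C@@H]1OC(=O)[C@H](C)CC | target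

## Step count and least certain steps

Total: 20 steps. Longest linear sequence: 20 steps, from 1 to 30.

**Step 12 (key step).** The most likely failure is slow ionisation. With the C7 substituent equatorial the α-carbonate is pseudo-equatorial, so its overlap with the alkene is poor, and palladium must come in over the β face of C8 beside C11. If ionisation stalls, the carbonate may simply transfer to the C11 hydroxyl or the substrate may decompose on prolonged heating. Fallback: set out from 17, the free allylic alcohol, and close the ring without palladium. A catalytic amount of Bi(OTf)3 in CH2Cl2 ionises the allylic alcohol, and the enol of the β-keto ester, which can reach C10 only from the α face, captures the allyl cation (acid-catalysed dehydrative allylation of a 1,3-dicarbonyl compound). The route is rejoined at 19 and no new compound is made on the way.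

**Step 2.** The likely failure is loss of water from the new tertiary carbinol, or drift of the double bonds toward the isomeric phenol, if the acid is strong enough to open the cyclopropane at a useful rate. Fallback: from 2, hydrogen bromide in acetic acid opens the ring by homoconjugate addition of bromide to give (5S)-5-(2-bromopropan-2-yl)-3-methylcyclohex-2-en-1-one F1. Silver-assisted hydrolysis (AgNO3, aqueous acetone) then returns to 3.

**Step 5.** The likely failure is poor control of C4. Either the Z geometry of the enolate erodes in the presence of the lithium alkoxide, or the rearrangement leaks between boat and chair transition states because the fully substituted allyl terminus makes the two methyl groups eclipse in the boat. Fallback: set C4 by auxiliary control, not by transition-state topology. From 4, Mitsunobu inversion with acetic acid gives the 9α-acetate F2, and its Ireland–Claisen rearrangement gives the acetic acid analogue of 9 lacking the C4 methyl, F3, with C5 set as before. F3 is coupled (pivaloyl mixed anhydride, lithiated auxiliary) with (R)-4-benzyloxazolidin-2-one to give the N-acyl oxazolidinone F4. Methylation of its sodium enolate (NaN(SiMe3)2, MeI) on the face away from the benzyl group gives the α-methyl imide F5, and LiOH/H2O2 releases 9.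

**Step 14.** The likely failure is loss of hydroxyl delivery at the hindered alkene (no reaction, or epoxidation from the wrong side), or opening of the epoxide by methanol at C8 instead of by the hemiketal at C9. Fallback: from 20, iodoketalisation with N-iodosuccinimide in methanol, in which the hemiketal oxygen attacks C9 from the α face as iodine adds to C8, gives the 8β-iodo-2α,9α-epoxy-2β-methoxy ketal F6. Kornblum oxidation of the iodide (AgBF4, DMSO, then Et3N) leads to ketone 23.

**Step 19.** The likely failure is slow acylation of the axial 9α-hydroxyl, which is partly hidden as the hemiketal and flanked by C2 and C4, so that base-mediated shift of the O8 acyl group followed by acylation of the freed equatorial hydroxyl becomes competitive. Fallback: reverse the order of the two acylations so that the slow one has no neighbouring ester. From 23, acid hydrolysis gives 9α,11-dihydroxy-10βH-eremophilane-2,8-dione F7. Tigloylation with 28 gives 11-hydroxy-9α-tigloyloxy-10βH-eremophilane-2,8-dione F8. Hydroxyl-directed reduction (Me4N[BH(OAc)3], acidic medium, no acyl shift) gives 8α,11-dihydroxy-9α-tigloyloxy-10βH-eremophilan-2-one F9. Fast Steglich esterification of the unhindered equatorial hydroxyl with 25 at 0 °C returns to 29.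

**Step 20.** The likely failure is elimination toward C7 (the tetrasubstituted alkene) through an ionised tertiary sulfamate, or thermal damage to the diester. Fallback: move the elimination to the robust ketal stage, where there is one ester and no ketone. From 26, Martin sulfurane in CH2Cl2 at low temperature gives 2α,9α-epoxy-2β-methoxy-8α-[(2R)-2-methylbutanoyloxy]-10βH-eremophil-11-ene F10, from which any isomeric alkene is removed. Acid hydrolysis gives 9α-hydroxy-8α-[(2R)-2-methylbutanoyloxy]-10βH-eremophil-11-en-2-one F11, and tigloylation with 28 gives 30 directly.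

## Further compounds

F0 | step 12 | none | none
F1 | step 2 | (5S)-5-(2-bromopropan-2-yl)-3-methylcyclohex-2-en-1-one | CC1=CC(=O)C[C@H](C1)C(C)(C)Br
F2 | step 5 | 9α-acetate, (1R,5S)-5-(2-hydroxypropan-2-yl)-3-methylcyclohex-2-en-1-yl acetate | CC1=C[C@H](OC(C)=O)C[C@H](C1)C(C)(C)O
F3 | step 5 | acetic acid analogue of 9 lacking the C4 methyl | OC(=O)C[C@@]1(C)C[C@H](C(C)(C)O)CC=C1
F4 | step 5 | N-acyl (R)-4-benzyloxazolidin-2-one of F3 | O=C(C[C@@]1(C)C[C@H](C(C)(C)O)CC=C1)N1[C@H](Cc2ccccc2)COC1=O
F5 | step 5 | α-methyl imide, N-acyl (R)-4-benzyloxazolidin-2-one of 9 | O=C([C@H](C)[C@@]1(C)C[C@H](C(C)(C)O)CC=C1)N1[C@H](Cc2ccccc2)COC1=O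
F6 | step 14 | 8β-iodo-2α,9α-epoxy-2β-methoxy-10βH-eremophilan-11-ol | CC(C)(O)[C@H]1C[C@@]2(C)[C@@H]3C[C@](OC)(C[C@@H]2C)O[C@@H]3[C@H]1I
F7 | step 19 | 9α,11-dihydroxy-10βH-eremophilane-2,8-dione | CC(C)(O)[C@H]1C[C@@]2(C)[C@H](CC(=O)C[C@@H]2C)[C@H](O)C1=O
F8 | step 19 | 11-hydroxy-9α-tigloyloxy-10βH-eremophilane-2,8-dione | CC(C)(O)[C@H]1C[C@@]2(C)[C@H](CC(=O)C[C@@H]2C)[C@H](OC(=O)/C(C)=C/C)C1=O
F9 | step 19 | 8α,11-dihydroxy-9α-tigloyloxy-10βH-eremophilan-2-one | CC(C)(O)[C@H]1C[C@@]2(C)[C@H](CC(=O)C[C@@H]2C)[C@H](OC(=O)/C(C)=C/C)[C@@H]1O
F10 | step 20 | 2α,9α-epoxy-2β-methoxy-8α-[(2R)-2-methylbutanoyloxy]-10βH-eremophil-11-ene | C=C(C)[C@H]1C[C@@]2(C)[C@@H]3C[C@](OC)(C[C@@H]2C)O[C@@H]3[C@@H]1OC(=O)[C@H](C)CC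
F11 | step 20 | 9α-hydroxy-8α-[(2R)-2-methylbutanoyloxy]-10βH-eremophil-11-en-2-one | C=C(C)[C@H]1C[C@@]2(C)[C@H](CC(=O)C[C@@H]2C)[C@H](O)[C@@H]1OC(=O)[C@H](C)CC
A1 | alternative 1 | tiglaldehyde, (E)-2-methylbut-2-enal | C/C=C(\C)C=O
A2 | alternative 1 | 2-silyloxydiene carrying C9 and C8 as a dioxolane | C=C(O[Si](C)(C)C(C)(C)C)/C=C/[C@H]1COC(C)(C)O1
A3 | alternative 1 | Diels–Alder adduct, ring A silyl enol ether with C6 aldehyde on C5 and dioxolane on C10 | O=C[C@@]1(C)[C@H](C=C(O[Si](C)(C)C(C)(C)C)C[C@@H]1C)[C@H]2COC(C)(C)O2
A4 | alternative 2 | ring A enone with the C6–C9 aldehyde arm on C5 | C=C(C)[C@H](CC=O)C[C@@]1(C)C=CC(=O)C[C@@H]1C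
A5 | alternative 2 | cis-fused decalin-2,9-dione | C=C(C)[C@H]1C[C@@]2(C)[C@H](CC(=O)C[C@@H]2C)C(=O)C1
A6 | alternative 3 | ring A bridged ketal with C5 methylene and tethered 2-substituted acrylate | C=C(C(=O)OC)[C@@H](O[Si](C)(C)C(C)(C)C)[C@H]1O[C@@]2(OC)C[C@H](C)C(=C)[C@@H]1C2
A7 | alternative 3 | tricyclic bridged ketal with C5 methyl, C7 methyl ester and C8 silyl ether | COC(=O)[C@H]1C[C@@]2(C)[C@@H]3C[C@](OC)(C[C@@H]2C)O[C@@H]3[C@@H]1O[Si](C)(C)C(C)(C)C
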